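**Strategy.** Ring A is cut at C1–C2 and C5–C10 (abietane numbering), a retro-Diels–Alder disconnection. It leaves the C20,O–C7 lactone fused to aromatic ring C as a 4-methylidene-isochroman-3-one, whose C10=C1 alkene is the dienophile, and a (Z)-2-(hydroxymethyl)butadiene (C2 to C5) hanging from C7 through the C6 carbinol. One intramolecular cycloaddition closes ring A and, across the lactone ring, ring B, giving the 2-oxabicyclo[2.2.2]octanone together with C5 and C10. It exploits C10 being at once lactone alpha-carbon and A/B bridgehead. C6 and C7 come from an asymmetric alkoxyallylboration, the diene from a silicon-tethered enyne metathesis, the C4 methyl from a late radical hydromethylation.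

Key step: step 11

Remark: atoms are named by abietane numbering throughout. The acetal carbon of the tetrahydropyranyl group (8, 10) and the tertiary carbinol carbon of 10 to 14 are carried as epimer mixtures, and both centres are removed before the key step.

Step 1
Reactants: 1 1,2,4-trimethoxybenzene; 2 acetone
Product: 3 2-(2,3,6-trimethoxyphenyl)propan-2-ol
Conditions: n-BuLi, TMEDA, THF, 0 °C; then 2, −78 °C to rt; H2O
Reagents that add atoms: none
Why: Directed ortho-metalation should occur at C3, the only position flanked by two methoxy groups, and the aryllithium then undergoes 1,2-addition to acetone.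

Step 2
Reactants: 3 2-(2,3,6-trimethoxyphenyl)propan-2-ol
Product: 4 1,2,4-trimethoxy-3-(propan-2-yl)benzene
Conditions: Et3SiH, CF3CO2H, CH2Cl2, 0 °C to rt
Reagents that add atoms: none
Why: Ionic hydrogenation, in which the tertiary benzylic cation stabilised by two ortho methoxy groups is trapped by hydride from the silane.

Step 3
Reactants: 4 1,2,4-trimethoxy-3-(propan-2-yl)benzene
Product: 5 2,4,5-trimethoxy-3-(propan-2-yl)benzaldehyde
Conditions: Cl2CHOCH3, TiCl4, CH2Cl2, −78 to 0 °C; aqueous work-up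
Reagents that add atoms: dichloromethyl methyl ether COC(Cl)Cl; water O
Why: Rieche formylation should go to the free position that is para to the 2-methoxy and ortho to the 4-methoxy group (future C8), the most electron-rich site, as in 1,2,4-trimethoxybenzene itself.

Step 4
Reactants: 5 2,4,5-trimethoxy-3-(propan-2-yl)benzaldehyde
Product: 6 2-bromo-3,4,6-trimethoxy-5-(propan-2-yl)benzaldehyde
Conditions: NBS, CH3CN, rt, dark
Reagents that add atoms: N-bromosuccinimide O=C1CCC(=O)N1Br
Why: Electrophilic aromatic bromination can only take the last free ring position (future C9), which is ortho to a methoxy group.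

Step 5
Reactants: 6 2-bromo-3,4,6-trimethoxy-5-(propan-2-yl)benzaldehyde; 7 2-(prop-2-en-1-yloxy)oxane (allyl tetrahydropyranyl ether)
Product: 8 (1R,2R)-1-[2-bromo-3,4,6-trimethoxy-5-(propan-2-yl)phenyl]-2-(oxan-2-yloxy)but-3-en-1-ol
Conditions: 7, s-BuLi, THF, −78 °C; (−)-Ipc2BOMe; BF3·OEt2; then 6, −78 °C; NaOH, H2O2, 0 °C to rt
Reagents that add atoms: none
Why: Brown asymmetric (Z)-gamma-alkoxyallylboration, in which the closed chair transition state of the Z allylborane gives the syn 1,2-diol monoether and the isopinocampheyl groups from (+)-alpha-pinene steer the allyl unit to the Si face of the aldehyde, which sets C7 and C6 as R,R.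

Step 6
Reactants: 8 (1R,2R)-1-[2-bromo-3,4,6-trimethoxy-5-(propan-2-yl)phenyl]-2-(oxan-2-yloxy)but-3-en-1-ol; 9 methyl pyruvate
Product: 10 (1R)-4-hydroxy-5,6,8-trimethoxy-4-methyl-1-[(1R)-1-(oxan-2-yloxy)prop-2-en-1-yl]-7-(propan-2-yl)-1,4-dihydro-3H-2-benzopyran-3-one
Conditions: n-BuLi (1 equiv), then t-BuLi (2 equiv), THF, −78 °C; then 9, −78 to 0 °C; H2O
Reagents that add atoms: none
Why: Bromine–lithium exchange on the lithium alkoxide of 8 gives an aryllithium that adds to the ketone of the pyruvate, and the neighbouring C7 alkoxide then closes the six-membered lactone by transesterification, while the new carbinol centre (future C10) forms as a mixture that step 10 removes.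

Step 7
Reactants: 10 (1R)-4-hydroxy-5,6,8-trimethoxy-4-methyl-1-[(1R)-1-(oxan-2-yloxy)prop-2-en-1-yl]-7-(propan-2-yl)-1,4-dihydro-3H-2-benzopyran-3-one
Product: 11 (1R)-4-hydroxy-1-[(1R)-1-hydroxyprop-2-en-1-yl]-5,6,8-trimethoxy-4-methyl-7-(propan-2-yl)-1,4-dihydro-3H-2-benzopyran-3-one
Conditions: pyridinium p-toluenesulfonate (cat.), MeOH, rt
Reagents that add atoms: none
Why: Acid-catalysed acetal exchange cleaves the tetrahydropyranyl ether and frees the C6 hydroxyl under conditions too mild to ionise the benzylic lactone C7–O bond.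

Step 8
Reactants: 11 (1R)-4-hydroxy-1-[(1R)-1-hydroxyprop-2-en-1-yl]-5,6,8-trimethoxy-4-methyl-7-(propan-2-yl)-1,4-dihydro-3H-2-benzopyran-3-one; 12 prop-2-yn-1-ol
Product: 13 (1R)-1-[(1R)-1-{[di(propan-2-yl)(prop-2-yn-1-yloxy)silyl]oxy}prop-2-en-1-yl]-4-hydroxy-5,6,8-trimethoxy-4-methyl-7-(propan-2-yl)-1,4-dihydro-3H-2-benzopyran-3-one
Conditions: iPr2SiCl2, Et3N, 12, CH2Cl2, 0 °C; then 11, imidazole, DMF, rt
Reagents that add atoms: dichlorodi(propan-2-yl)silane CC(C)[Si](Cl)(Cl)C(C)C
Why: Mixed silyl ketal formation should occur only at the secondary allylic C6 hydroxyl, because the tertiary alpha-hydroxy lactone carbinol is too hindered for the bulky chlorosilane.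

Step 9
Reactants: 13 (1R)-1-[(1R)-1-{[di(propan-2-yl)(prop-2-yn-1-yloxy)silyl]oxy}prop-2-en-1-yl]-4-hydroxy-5,6,8-trimethoxy-4-methyl-7-(propan-2-yl)-1,4-dihydro-3H-2-benzopyran-3-one
Product: 14 (1R)-1-[(4R)-6-ethenyl-2,2-di(propan-2-yl)-4,7-dihydro-1,3,2-dioxasilepin-4-yl]-4-hydroxy-5,6,8-trimethoxy-4-methyl-7-(propan-2-yl)-1,4-dihydro-3H-2-benzopyran-3-one
Conditions: second-generation Grubbs catalyst (5 mol %), ethylene (1 atm), CH2Cl2, 40 °C
Reagents that add atoms: none
Why: Ring-closing enyne metathesis in the exo mode forms the seven-membered silyl ketal ring, which places the vinyl group (C3=C2) on C4 and forces C19 and C6 to be cis on the new C4=C5 bond.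

Step 10
Reactants: 14 (1R)-1-[(4R)-6-ethenyl-2,2-di(propan-2-yl)-4,7-dihydro-1,3,2-dioxasilepin-4-yl]-4-hydroxy-5,6,8-trimethoxy-4-methyl-7-(propan-2-yl)-1,4-dihydro-3H-2-benzopyran-3-one
Product: 15 (1R)-1-[(4R)-6-ethenyl-2,2-di(propan-2-yl)-4,7-dihydro-1,3,2-dioxasilepin-4-yl]-5,6,8-trimethoxy-4-methylidene-7-(propan-2-yl)-1,4-dihydro-3H-2-benzopyran-3-one
Conditions: Martin sulfurane Ph2S[OC(CF3)2Ph]2, CH2Cl2, 0 °C to rt
Reagents that add atoms: none
Why: Dehydration of the tertiary benzylic alcohol can lose a proton only from the methyl group, which unveils the alpha-methylidene lactone (C10=C1).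

Step 11
Reactants: 15 (1R)-1-[(4R)-6-ethenyl-2,2-di(propan-2-yl)-4,7-dihydro-1,3,2-dioxasilepin-4-yl]-5,6,8-trimethoxy-4-methylidene-7-(propan-2-yl)-1,4-dihydro-3H-2-benzopyran-3-one
Product: 17 (5S,6R,7R,10R)-6,19-dihydroxy-11,12,14-trimethoxyabieta-3,8,11,13-tetraen-20,7-olide, via triene diol 16 (not isolated)
Conditions: HF·pyridine, THF, 0 °C; then toluene, BHT, 110 °C
Reagents that add atoms: none
Why: Fluoride removes the silyl ketal and the freed triene 16 undergoes a thermal, concerted but asynchronous normal-demand [4+2] cycloaddition between the C2=C3–C4=C5 diene and the lactone-activated C10=C1 alkene; the closest known type is the type 1 intramolecular Diels–Alder reaction of a 1,3,9-decatriene with an internally activated alpha-methylene ester dienophile. Ring A closes by the [4+2] mode itself (bonds C1–C2 and C5–C10), and ring B closes in the same event as the third six-membered bridge across the lactone ring, which bends into a shallow boat and becomes the 2-oxabicyclo[2.2.2]octan-3-one. C10 is controlled by C7, because C6 holds the diene over one face of the lactone ring and C5 can reach C10 only from that face. C5 is controlled by the C6 carbinol through allylic 1,3-strain: the C19 group, cis to C6 on the diene, forces H6 into the diene plane, so C7 with the dienophile lies under one diene face and the C6 hydroxyl points away, which gives H5 cis to that hydroxyl. The step needs the endo orientation in which C3 and C4 lie over the lactone carbonyl and not over ring C, and this is secured by the same allylic strain, by secondary overlap with C20=O and possibly by a hydrogen bond from the C19 hydroxyl to the lactone. Regiochemistry is fixed by the tether, and the new alkene ends up at C3=C4 with the hydroxymethyl group on C4.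

Step 12
Reactants: 17 (5S,6R,7R,10R)-6,19-dihydroxy-11,12,14-trimethoxyabieta-3,8,11,13-tetraen-20,7-olide
Product: 19 (4S,5S,6R,7R,10R)-6,19-dihydroxy-11,12,14-trimethoxyabieta-8,11,13-trien-20,7-olide, via sulfonylhydrazide 18 (not isolated)
Conditions: CH2O (aq.), CH3SO2NHNH2, THF, rt; then 17, Fe(acac)3 (30 mol %), PhSiH3, THF/MeOH, rt; then MeOH, 60 °C
Reagents that add atoms: formaldehyde C=O; methanesulfonyl hydrazide CS(=O)(=O)NN (its atoms stay only in 18)
Why: Radical olefin hydromethylation by metal-hydride hydrogen atom transfer, in which the Markovnikov tertiary C4 radical should add to the formaldehyde sulfonylhydrazone from the alpha face, opposite the axial C20 carbonyl on C10, and loss of sulfinate and N2 from 18 then leaves the alpha methyl group with the hydroxymethyl group beta.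

Step 13
Reactants: 19 (4S,5S,6R,7R,10R)-6,19-dihydroxy-11,12,14-trimethoxyabieta-8,11,13-trien-20,7-olide
Product: 20 (4S,5S,6R,7R,10R)-6,19-dihydroxy-12-methoxy-11,14-dioxoabieta-8,12-dien-20,7-olide
Conditions: (NH4)2Ce(NO3)6, CH3CN/H2O, 0 °C
Reagents that add atoms: water O
Why: Oxidative demethylation by the tetravalent cerium salt converts the para-related C11 and C14 methoxy groups into the para-quinone carbonyls and leaves the C12 methoxy group as a vinylogous ester.

Step 14
Reactants: 20 (4S,5S,6R,7R,10R)-6,19-dihydroxy-12-methoxy-11,14-dioxoabieta-8,12-dien-20,7-olide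
Product: 21 (4S,5S,6R,7R,10R)-6,12,19-trihydroxy-11,14-dioxoabieta-8,12-dien-20,7-olide (CNP0339604.1)
Conditions: BCl3, CH2Cl2, −78 °C; then H2O
Reagents that add atoms: none
Why: Chelation of boron between the C11 carbonyl and the C12 methoxy oxygen should allow selective Lewis-acid O-demethylation of the vinylogous ester at low temperature, sparing the lactone and the free alcohols.

**Compound list**

1 | 1,2,4-trimethoxybenzene | COc1ccc(OC)c(OC)c1 | starting material
2 | acetone | CC(C)=O | starting material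
3 | 2-(2,3,6-trimethoxyphenyl)propan-2-ol | COc1ccc(OC)c(OC)c1C(C)(C)O | intermediate
4 | 1,2,4-trimethoxy-3-(propan-2-yl)benzene | COc1ccc(OC)c(OC)c1C(C)C | intermediate
5 | 2,4,5-trimethoxy-3-(propan-2-yl)benzaldehyde | COc1c(C=O)cc(OC)c(OC)c1C(C)C | intermediate
6 | 2-bromo-3,4,6-trimethoxy-5-(propan-2-yl)benzaldehyde | COc1c(C=O)c(Br)c(OC)c(OC)c1C(C)C | intermediate
7 | 2-(prop-2-en-1-yloxy)oxane | C=CCOC1CCCCO1 | starting material
8 | (1R,2R)-1-[2-bromo-3,4,6-trimethoxy-5-(propan-2-yl)phenyl]-2-(oxan-2-yloxy)but-3-en-1-ol (both acetal epimers) | COc1c([C@@H](O)[C@H](OC2CCCCO2)C=C)c(Br)c(OC)c(OC)c1C(C)C | intermediate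
9 | methyl pyruvate (methyl 2-oxopropanoate) | CC(=O)C(=O)OC | starting material
10 | (1R)-4-hydroxy-5,6,8-trimethoxy-4-methyl-1-[(1R)-1-(oxan-2-yloxy)prop-2-en-1-yl]-7-(propan-2-yl)-1,4-dihydro-3H-2-benzopyran-3-one (epimers at C4 of the ring and at the acetal carbon) | COc1c2c(c(OC)c(OC)c1C(C)C)C(C)(O)C(=O)O[C@H]2[C@H](OC1CCCCO1)C=C | intermediate
11 | (1R)-4-hydroxy-1-[(1R)-1-hydroxyprop-2-en-1-yl]-5,6,8-trimethoxy-4-methyl-7-(propan-2-yl)-1,4-dihydro-3H-2-benzopyran-3-one | COc1c2c(c(OC)c(OC)c1C(C)C)C(C)(O)C(=O)O[C@H]2[C@H](O)C=C | intermediate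
12 | prop-2-yn-1-ol | C#CCO | starting material
13 | (1R)-1-[(1R)-1-{[di(propan-2-yl)(prop-2-yn-1-yloxy)silyl]oxy}prop-2-en-1-yl]-4-hydroxy-5,6,8-trimethoxy-4-methyl-7-(propan-2-yl)-1,4-dihydro-3H-2-benzopyran-3-one | COc1c2c(c(OC)c(OC)c1C(C)C)C(C)(O)C(=O)O[C@H]2[C@H](O[Si](C(C)C)(C(C)C)OCC#C)C=C | intermediate
14 | (1R)-1-[(4R)-6-ethenyl-2,2-di(propan-2-yl)-4,7-dihydro-1,3,2-dioxasilepin-4-yl]-4-hydroxy-5,6,8-trimethoxy-4-methyl-7-(propan-2-yl)-1,4-dihydro-3H-2-benzopyran-3-one | COc1c2c(c(OC)c(OC)c1C(C)C)C(C)(O)C(=O)O[C@H]2[C@@H]1O[Si](C(C)C)(C(C)C)OCC(C=C)=C1 | intermediate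
15 | (1R)-1-[(4R)-6-ethenyl-2,2-di(propan-2-yl)-4,7-dihydro-1,3,2-dioxasilepin-4-yl]-5,6,8-trimethoxy-4-methylidene-7-(propan-2-yl)-1,4-dihydro-3H-2-benzopyran-3-one | COc1c2c(c(OC)c(OC)c1C(C)C)C(=C)C(=O)O[C@H]2[C@@H]1O[Si](C(C)C)(C(C)C)OCC(C=C)=C1 | intermediate
16 | (1R)-1-[(1R,2Z)-1-hydroxy-3-(hydroxymethyl)penta-2,4-dien-1-yl]-5,6,8-trimethoxy-4-methylidene-7-(propan-2-yl)-1,4-dihydro-3H-2-benzopyran-3-one | COc1c2c(c(OC)c(OC)c1C(C)C)C(=C)C(=O)O[C@H]2[C@H](O)/C=C(\CO)C=C | intermediate
17 | (5S,6R,7R,10R)-6,19-dihydroxy-11,12,14-trimethoxyabieta-3,8,11,13-tetraen-20,7-olide (6α-OH, 7β-O, H5α) | CC(C)c1c(OC)c(OC)c2c(c1OC)[C@H]1OC(=O)[C@@]23CCC=C(CO)[C@@H]3[C@H]1O | intermediate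
18 | N'-{[(4S,5S,6R,7R,10R)-6,19-dihydroxy-11,12,14-trimethoxy-20-oxo-7,20-epoxy-18-norabieta-8,11,13-trien-4-yl]methyl}methanesulfonohydrazide (the 4α-CH2NHNHSO2CH3 adduct of 17) | CC(C)c1c(OC)c(OC)c2c(c1OC)[C@H]1OC(=O)[C@@]23CCC[C@](CNNS(C)(=O)=O)(CO)[C@@H]3[C@H]1O | intermediate
19 | (4S,5S,6R,7R,10R)-6,19-dihydroxy-11,12,14-trimethoxyabieta-8,11,13-trien-20,7-olide | CC(C)c1c(OC)c(OC)c2c(c1OC)[C@H]1OC(=O)[C@@]23CCC[C@](C)(CO)[C@@H]3[C@H]1O | intermediate
20 | (4S,5S,6R,7R,10R)-6,19-dihydroxy-12-methoxy-11,14-dioxoabieta-8,12-dien-20,7-olide | CC(C)C1=C(OC)C(=O)C2=C(C1=O)[C@H]1OC(=O)[C@@]23CCC[C@](C)(CO)[C@@H]3[C@H]1O | intermediate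
21 | (4S,5S,6R,7R,10R)-6,12,19-trihydroxy-11,14-dioxoabieta-8,12-dien-20,7-olide | CC(C)C1=C(O)C(=O)C2=C(C1=O)[C@H]1OC(=O)[C@@]23CCC[C@](C)(CO)[C@@H]3[C@H]1O | target

**Step count and risk**

Total steps: 14. Longest linear sequence: 14 steps (from 1).

Steps most likely to fail:

Step 11. The cycloaddition has to pass through a boat-shaped lactone ring, so oligomerisation of the exposed methylidene lactone or oxa-Michael addition of its free hydroxyls may outrun ring closure, and the endo preference may erode at the temperature needed. The fallback sets out from 15 and moves the dienophile to the aldehyde oxidation level. Reduction of 15 with i-Bu2AlH (CH2Cl2, −78 °C) should give the lactol (1R)-1-[(4R)-6-ethenyl-2,2-di(propan-2-yl)-4,7-dihydro-1,3,2-dioxasilepin-4-yl]-5,6,8-trimethoxy-4-methylidene-7-(propan-2-yl)-3,4-dihydro-1H-2-benzopyran-3-ol F1. HF·pyridine then frees the lactol triol F2. On warming in toluene, the open 2-arylacrolein tautomer of F2 is the more reactive dienophile and needs no bicyclic transition state; the same allylic strain and the endo preference of the formyl group should give the same C5 and C10 configuration, and the adduct closes to the bridged lactol (5S,6R,7R,10R)-7,20-epoxy-11,12,14-trimethoxyabieta-3,8,11,13-tetraene-6,19,20-triol F3. Ag2CO3 on Celite (toluene, rt), which oxidises hemiacetals much faster than alcohols, should convert F3 into the lactone, and the route is rejoined at 17.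

Step 12. The tertiary C4 radical may be trapped with poor facial selectivity, or simple hydrogenation of the alkene by hydrogen atom transfer may compete with carbon–carbon bond formation. The fallback sets out from 17. Hydroxyl-directed Simmons–Smith cyclopropanation (Et2Zn, CH2I2, CH2Cl2, 0 °C) should deliver the methylene to the alpha face, guided by the 19- and 6α-hydroxyls and away from the axial C20 carbonyl, to give the cyclopropane (5S,6R,7R,10R)-6,19-dihydroxy-11,12,14-trimethoxy-3α,18-cycloabieta-8,11,13-trien-20,7-olide F4. Hydrogenolysis of the least hindered cyclopropane bond C3–C18 (H2, PtO2, AcOH, rt) turns the methylene into the 4α-methyl group, and the route is rejoined at 19.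

Step 6. Proton transfer from the enolisable pyruvate to the hindered aryllithium may compete with carbonyl addition and return the debrominated arene. The fallback sets out from 8. The same bromine–lithium exchange is quenched with dimethyl oxalate, which cannot enolise; addition and lactonisation by the C7 alkoxide should give the keto lactone (1R)-5,6,8-trimethoxy-1-[(1R)-1-(oxan-2-yloxy)prop-2-en-1-yl]-7-(propan-2-yl)-1H-2-benzopyran-3,4-dione F5. CH3MgBr (THF, −78 °C) should add to the more electrophilic ketone carbonyl of F5, and the route is rejoined at 10.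

**Further compounds**

F1 | step 11 | (1R)-1-[(4R)-6-ethenyl-2,2-di(propan-2-yl)-4,7-dihydro-1,3,2-dioxasilepin-4-yl]-5,6,8-trimethoxy-4-methylidene-7-(propan-2-yl)-3,4-dihydro-1H-2-benzopyran-3-ol | COc1c2c(c(OC)c(OC)c1C(C)C)C(=C)C(O)O[C@H]2[C@@H]1O[Si](C(C)C)(C(C)C)OCC(C=C)=C1
F2 | step 11 | (1R)-1-[(1R,2Z)-1-hydroxy-3-(hydroxymethyl)penta-2,4-dien-1-yl]-5,6,8-trimethoxy-4-methylidene-7-(propan-2-yl)-3,4-dihydro-1H-2-benzopyran-3-ol | COc1c2c(c(OC)c(OC)c1C(C)C)C(=C)C(O)O[C@H]2[C@H](O)/C=C(\CO)C=C
F3 | step 11 | (5S,6R,7R,10R)-7,20-epoxy-11,12,14-trimethoxyabieta-3,8,11,13-tetraene-6,19,20-triol | CC(C)c1c(OC)c(OC)c2c(c1OC)[C@H]1OC(O)[C@@]23CCC=C(CO)[C@@H]3[C@H]1O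
F4 | step 12 | (5S,6R,7R,10R)-6,19-dihydroxy-11,12,14-trimethoxy-3α,18-cycloabieta-8,11,13-trien-20,7-olide | CC(C)c1c(OC)c(OC)c2c(c1OC)[C@H]1OC(=O)[C@@]23CC[C@H]4C[C@@]4(CO)[C@@H]3[C@H]1O
F5 | step 6 | (1R)-5,6,8-trimethoxy-1-[(1R)-1-(oxan-2-yloxy)prop-2-en-1-yl]-7-(propan-2-yl)-1H-2-benzopyran-3,4-dione | COc1c2c(c(OC)c(OC)c1C(C)C)C(=O)C(=O)O[C@H]2[C@H](OC1CCCCO1)C=C
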